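- The dusk run holds 22.0% of its electrophile at 30.0 min and 20.8% at 60.0 min, and the spring run ends at 21.8%, so both flasks come to a stop at about the same level.

in all of them: electrophile 0.020 M

| charge | nucleophile | free base | remark | time |
|---|---|---|---|---|
| dusk | 0.016 M | 6.1 mM | run made earlier |  |
| spring | 0.016 M | 36 mM | run made earlier |  |
| teal | 0.0160 M | 20.0 mM |  | 1.5 h |
| amber | 0.0160 M | 10.0 mM |  | 1.5 h |
| violet | 0.0160 M | 40.0 mM |  | 1.5 h |

| run | time / min | electrophile / % | target / % |
|---|---|---|---|
| dusk | 4.00 | 32.6 | 68.0 |
| dusk | 12.0 | 24.4 | 74.8 |
| dusk | 20.0 | 23.7 | 77.9 |
| dusk | 30.0 | 22.0 | 79.1 |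
| dusk | 50.0 | 21.6 | 78.0 |
| dusk | 60.0 | 20.8 | 79.7 |
| spring | 5.00 | 26.0 | 75.1 |
| spring | 8.00 | 24.7 | 75.6 |
| spring | 15.0 | 22.2 | 78.2 |
| spring | 25.0 | 21.8 | 78.5 |
| spring | 40.0 | 22.5 | 77.9 |
| spring | 60.0 | 21.8 | 77.3 |

(standard deviation of a reading: 1 percentage point)

- what was read earlier has a scatter of 1 percentage point, one standard deviation
- a reading or a percentage of target counts all its forms, free or not

1. part of the electrophile that has reacted at the end, teal
2. part of the electrophile that has reacted at the end, amber
3. part of the electrophile that has reacted at the end, violet
4. what raising the concentration of free base from its lowest to its highest value here does to the part of the electrophile that has reacted (changes below 5 percentage points count as none) (no change / it rises / it falls)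

- One number folds the charges together: the reach, the nucleophile charged as a fraction of the electrophile charged, 80.0%.
- With one nucleophile going per electrophile, the reach is the ceiling on the part of the electrophile that reacts in these flasks, where the nucleophile is the limiting reagent.
- Teal, amber and violet share this reach, so the reckoning here puts each just under it, as the last readings stand at 79.2% reacted in dusk and 78.2% in spring.
- A second number tests whether one is enough: free base per electrophile. It is 30.5% in dusk, below the reach, and 180% in spring, yet the two ends differ by 1 percentage point, which is the size of the scatter.
- Amber at 50.0% lies inside that span, and violet at 200% lies a little beyond it.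
- Time adds nothing expected, since the dusk stop at 30.0 min comes well before 1.5 h.
- The forecast gave 79% for teal, 79% for amber and 79% for violet, each from 76.5% to 81%, with trend "no change", reading the plateau as “stoichiometric exhaustion of the nucleophile”.
- The flasks give 77.9% for teal, 78.0% for amber and 77.8% for violet, a change of −0.16 points across the free base, so the trend is no change. Teal ends with 0% of its nucleophile free and 2.10 × 10⁻⁴ M of self-condensation product, which took two nucleophile each, or 2.10% of the electrophile charge; the reach less this share is 77.9%.

    electrophile + nucleophile → acid set free + target (k = 5.60 /M/s)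
    nucleophile + acid set free ⇌ protonated nucleophile, settled at all times (K = 1100 /M)
    acid set free + free base ⇌ salt of the base (K = 100 /M, k = 2.60 /M/s)
    2 nucleophile → self-condensation product (k = 0.250 /M/s)
    crystals ⇌ target, rate k5*(cs5 - [target]) while solid is left; crystals form when [target] > cs5 (solubility = 16.0 mM, k = 0.260 /s)

- A neighbour of teal, charged with 0.0096 M of nucleophile, has a reach of 48.0%. Computed, that flask reaches 47.3%, with 52.7% of its electrophile left.

The data are simulated on assumed constants; noise was put on by code.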